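**Retrosynthetic overview**

- The N-methoxy-4-pyridone ring is traced back to a 4-pyranone (5,6,7,8-tetrahydrochromen-4-one) by exchanging N-OMe for the ring oxygen. The benzyl ether on the C2 hydroxymethyl group is removed before any N–O bond exists.
- The pyranone O1–C2 bond is opened to a 2-acylcyclohexanone whose acyl chain is a β-methoxy enone; acid closes it again with loss of methanol.
- The carbocycle is a disguised cyclohex-2-enone: ring-fusion carbon C8a is the former carbonyl carbon, C4a the former α-carbon, and the octyl-bearing C5 the former β-carbon. One conjugate addition therefore fixes the lone stereocentre at C5 and leaves a nucleophile on C4a for the bond to the C4 carbonyl.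
- The C5–octyl and C4a–C4 bonds are made together from cyclohex-2-enone, octylmagnesium bromide and an N-acylbenzotriazole. That acyl donor comes from methyl methoxyacetate and benzyloxyacetyl chloride.
- Ring order: the carbocycle is bought, the oxygen heterocycle is closed onto it, and that ring is then converted into the N-methoxy pyridone ring.

Key step: step 5

Remark: the tetrasubstituted enol-ether double bond of the acyl fragment is carried as an E/Z mixture from the enol methylation to the pyranone closure, where its geometry is lost, and the 2-acylcyclohexanone is drawn as the diketone although it should be largely enolised; TaniaPhos stands for 1-[α-(dimethylamino)-2-(diphenylphosphino)benzyl]-2-(diphenylphosphino)ferrocene, used as the enantiomer that delivers (R)-3-alkylcyclohexanones (the sense is to be checked on the simply protonated adduct before the acyl donor is committed).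

**Route**

Step 1
Reactants: 1 methyl 2-methoxyacetate; 2 2-(benzyloxy)acetyl chloride
Product: 4 methyl 4-(benzyloxy)-2-methoxy-3-oxobutanoate, via lithium 1,2-dimethoxyethen-1-olate 3 (not isolated)
Conditions: LiN(iPr)2 (2.1 equiv), THF, −78 °C, 1 (2.1 equiv); then 2 (1.0 equiv), −78 °C; cold 1 M HCl quench
Reagents that add atoms: none
Why: Crossed Claisen acylation, in which the lithium ester enolate 3 attacks the far more electrophilic acid chloride at carbon and the second equivalent of enolate deprotonates the acidic β-keto ester as it forms, shielding it from further acylation.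

Step 2
Reactants: 4 methyl 4-(benzyloxy)-2-methoxy-3-oxobutanoate
Product: 6 methyl 4-(benzyloxy)-2,3-dimethoxybut-2-enoate (E/Z mixture), via methyl 4-(benzyloxy)-2,3,3-trimethoxybutanoate 5 (not isolated)
Conditions: HC(OMe)3, cat. p-TsOH·H2O, MeOH, 50 °C; then toluene, 110 °C, MeOH distilled off
Reagents that add atoms: trimethyl orthoformate, COC(OC)OC; methanol, CO
Why: Acid-catalysed ketalisation by the orthoformate and thermal loss of methanol toward the acidic C2–H should give the ester-conjugated (push–pull) enol ether, the usual way from acetoacetates to 3-methoxybut-2-enoates.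

Step 3
Reactants: 6 methyl 4-(benzyloxy)-2,3-dimethoxybut-2-enoate
Product: 7 4-(benzyloxy)-2,3-dimethoxybut-2-enoic acid (E/Z mixture)
Conditions: LiOH·H2O, THF/MeOH/H2O, 40 °C; then 1 M HCl to pH 3, 0 °C
Reagents that add atoms: lithium hydroxide, [Li+].[OH-]
Why: Ester saponification by hydroxide; the vinylogous-carbonate enol ether resists base and should tolerate a brief, cold acidification to pH 3, which avoids hydrolysis to the decarboxylation-prone β-keto acid.

Step 4
Reactants: 7 4-(benzyloxy)-2,3-dimethoxybut-2-enoic acid
Product: 8 1-[4-(benzyloxy)-2,3-dimethoxybut-2-enoyl]-1H-benzotriazole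
Conditions: 1H-benzotriazole (4 equiv), SOCl2 (1.05 equiv), CH2Cl2, rt, 30 min; then 7, rt
Reagents that add atoms: 1H-benzotriazole, c1ccc2[nH]nnc2c1
Why: Carboxylic acid activation by the thionyl chloride–benzotriazole reagent (sulfinylbis(benzotriazole) formed in the flask, HCl buffered by excess benzotriazole) should give the bench-stable N-acylbenzotriazole under anhydrous conditions that leave the benzyl and enol ethers intact.

Step 5
Reactants: 9 cyclohex-2-en-1-one; 10 octylmagnesium bromide; 8 1-[4-(benzyloxy)-2,3-dimethoxybut-2-enoyl]-1H-benzotriazole
Product: 12 (3R)-2-[4-(benzyloxy)-2,3-dimethoxybut-2-enoyl]-3-octylcyclohexan-1-one, via bromomagnesium (3R)-3-octylcyclohex-1-en-1-olate 11 (not isolated)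
Conditions: 9 (2.3 equiv), CuCl (5 mol%), TaniaPhos (6 mol%), Et2O, 0 °C, 10 (2.2 equiv, Et2O) added slowly; then −78 °C, 8 (1.0 equiv) in THF, −78 to −20 °C; aq. NH4Cl
Reagents that add atoms: none
Why: Proposed new method: the CuCl–TaniaPhos complex (monovalent copper) is transmetallated by 10, binds the enone 9, transfers octyl to C3 through a trivalent-copper intermediate and releases the regiodefined bromomagnesium enolate 11, whose C2 then attacks the acyl carbonyl of 8 and expels benzotriazolide to give the chelated magnesium β-diketonate of 12. The closest known reaction types are the copper/ferrocenyl-diphosphine catalysed asymmetric conjugate addition of Grignard reagents to cyclic enones with in situ trapping of the magnesium enolate by carbon electrophiles, and the C-acylation of lithium and magnesium ketone enolates by N-acylbenzotriazoles; their one-pot union with a tetrasubstituted, vinylogously deactivated acyl donor has not been shown. No ring closes here: the step forms the C5–octyl and C4a–C4 bonds (target numbering) and so delivers the complete open-chain precursor of the heterocycle. The C3 stereocentre (C5 of the target) is set by the chiral diphosphine on copper through enantioface selection on the enone, whereas the new C2 centre is of no consequence because it becomes sp2. The step needs 1,4- over 1,2-addition and enantioface selectivity, both secured by the ligated copper catalyst in Et2O, and C-acylation at C2 rather than O-acylation or reaction at C6, secured by the regiospecific magnesium enolate, the chelating acyl donor and the cold addition. About two equivalents of 11 per 8 are used, and 8 is added only after 10 is consumed, so that proton transfer from the acidic product to unreacted enolate does not cap conversion of the valuable acyl donor and no Grignard reagent is left to attack it.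

Step 6
Reactants: 12 (3R)-2-[4-(benzyloxy)-2,3-dimethoxybut-2-enoyl]-3-octylcyclohexan-1-one
Product: 13 (5R)-2-[(benzyloxy)methyl]-3-methoxy-5-octyl-5,6,7,8-tetrahydro-4H-chromen-4-one
Conditions: CF3CO2H, CH2Cl2, rt
Reagents that add atoms: none
Why: Acid-promoted 6-endo oxa-Michael addition of the ring-ketone enol oxygen to the β-methoxy enone carbon and loss of methanol (addition–elimination) is the standard closure of 4-pyranones; only that oxygen can reach the β-carbon, and the C5 stereocentre is not enolisable.

Step 7
Reactants: 13 (5R)-2-[(benzyloxy)methyl]-3-methoxy-5-octyl-5,6,7,8-tetrahydro-4H-chromen-4-one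
Product: 14 (5R)-2-(hydroxymethyl)-3-methoxy-5-octyl-5,6,7,8-tetrahydro-4H-chromen-4-one
Conditions: H2 (1 atm), 10% Pd/C, EtOAc, rt, stopped after one equivalent of H2
Reagents that add atoms: none
Why: Hydrogenolysis of the benzyl ether over Pd/C at ambient pressure should leave the 4-pyranone ring and its methyl enol ether unreduced, and it is placed here because no N–O bond is yet present.

Step 8
Reactants: 14 (5R)-2-(hydroxymethyl)-3-methoxy-5-octyl-5,6,7,8-tetrahydro-4H-chromen-4-one
Product: 16 (5R)-2-(hydroxymethyl)-1,3-dimethoxy-5-octyl-5,6,7,8-tetrahydroquinolin-4(1H)-one, via (3R)-2-[4-hydroxy-2-methoxy-3-(methoxyamino)but-2-enoyl]-3-octylcyclohexan-1-one 15 (not isolated)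
Conditions: MeONH2·HCl (10 equiv), pyridine/EtOH 1:1, 90 °C, sealed tube
Reagents that add atoms: O-methylhydroxylamine hydrochloride, CON.Cl
Why: Proposed new method: the α-effect nitrogen of MeONH2 should add in conjugate fashion at C2 of the pyranone, the ring then opens to the N-methoxy enaminone 15 and recloses by condensation of its NH on the C8a carbonyl (six-membered, loss of water), the vinylogous-ester C4 carbonyl being too deactivated to form an oxime; the closest known reaction type is the conversion of 4-pyranones into 1-hydroxy-4-pyridinones with hydroxylamine and into N-substituted 4-pyridones with primary amines, not yet shown for O-methylhydroxylamine on a fully substituted fused pyranone.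

**Compound list**

1 | methyl 2-methoxyacetate | COCC(=O)OC | starting material
2 | 2-(benzyloxy)acetyl chloride | O=C(Cl)COCc1ccccc1 | starting material
3 | lithium 1,2-dimethoxyethen-1-olate | [Li]OC(OC)=COC | intermediate
4 | methyl 4-(benzyloxy)-2-methoxy-3-oxobutanoate | COC(=O)C(OC)C(=O)COCc1ccccc1 | intermediate
5 | methyl 4-(benzyloxy)-2,3,3-trimethoxybutanoate | COC(=O)C(OC)C(OC)(OC)COCc1ccccc1 | intermediate
6 | methyl 4-(benzyloxy)-2,3-dimethoxybut-2-enoate (E/Z mixture) | COC(=O)C(OC)=C(OC)COCc1ccccc1 | intermediate
7 | 4-(benzyloxy)-2,3-dimethoxybut-2-enoic acid (E/Z mixture) | OC(=O)C(OC)=C(OC)COCc1ccccc1 | intermediate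
8 | 1-[4-(benzyloxy)-2,3-dimethoxybut-2-enoyl]-1H-benzotriazole | O=C(C(OC)=C(OC)COCc1ccccc1)n1nnc2ccccc21 | intermediate
9 | cyclohex-2-en-1-one | O=C1C=CCCC1 | starting material
10 | octylmagnesium bromide | CCCCCCCC[Mg]Br | starting material
11 | bromomagnesium (3R)-3-octylcyclohex-1-en-1-olate | CCCCCCCC[C@@H]1CCCC(O[Mg]Br)=C1 | intermediate
12 | (3R)-2-[4-(benzyloxy)-2,3-dimethoxybut-2-enoyl]-3-octylcyclohexan-1-one (C2 labile) | CCCCCCCC[C@@H]1CCCC(=O)C1C(=O)C(OC)=C(OC)COCc1ccccc1 | intermediate
13 | (5R)-2-[(benzyloxy)methyl]-3-methoxy-5-octyl-5,6,7,8-tetrahydro-4H-chromen-4-one | CCCCCCCC[C@@H]1CCCC2=C1C(=O)C(OC)=C(COCc1ccccc1)O2 | intermediate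
14 | (5R)-2-(hydroxymethyl)-3-methoxy-5-octyl-5,6,7,8-tetrahydro-4H-chromen-4-one | CCCCCCCC[C@@H]1CCCC2=C1C(=O)C(OC)=C(CO)O2 | intermediate
15 | (3R)-2-[4-hydroxy-2-methoxy-3-(methoxyamino)but-2-enoyl]-3-octylcyclohexan-1-one | CCCCCCCC[C@@H]1CCCC(=O)C1C(=O)C(OC)=C(CO)NOC | intermediate
16 | (5R)-2-(hydroxymethyl)-1,3-dimethoxy-5-octyl-5,6,7,8-tetrahydroquinolin-4(1H)-one | CCCCCCCC[C@@H]1CCCc2c1c(=O)c(OC)c(CO)n2OC | target

**Step count and risks**

Total step count: 8. Longest linear sequence: 8 steps (from 1 through steps 1 to 8; 9 and 10 are bought and enter at step 5).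

Steps most likely to fail:

1. Step 5. The hindered, electronically deactivated acyl donor may react too slowly with the aggregated magnesium enolate, so that O-acylation, proton transfer and loss of enolate regiochemistry take over. The fallback sets out from 6 (with 9 and 10) and comes back at 12, using the well-established aldol trapping of these magnesium enolates followed by oxidation.
   - Ester 6 would be reduced with iBu2AlH (CH2Cl2, −78 °C, Rochelle-salt work-up) to 4-(benzyloxy)-2,3-dimethoxybut-2-en-1-ol F1.
   - MnO2 (CH2Cl2, rt) would oxidise it to 4-(benzyloxy)-2,3-dimethoxybut-2-enal F2.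
   - Enolate 11, generated exactly as in step 5, would be trapped at −78 °C by F2 to give (3R)-2-[4-(benzyloxy)-1-hydroxy-2,3-dimethoxybut-2-en-1-yl]-3-octylcyclohexan-1-one F3, as a diastereomer mixture at centres that later become sp2.
   - Dess–Martin periodinane buffered with NaHCO3 (CH2Cl2, rt) would oxidise F3 to the diketone 12.

2. Step 8. The weakly basic alkoxyamine may fail to open the fully substituted pyranone, or the opened enaminone may not reclose. The fallback sets out from 14 and comes back at 16.
   - Exchange with the smaller, more nucleophilic parent hydroxylamine (NH2OH·HCl, pyridine, reflux), the known pyranone to 1-hydroxy-4-pyridinone conversion, would give (5R)-1-hydroxy-2-(hydroxymethyl)-3-methoxy-5-octyl-5,6,7,8-tetrahydroquinolin-4(1H)-one F4.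
   - Its acidic N-hydroxy group would then be methylated selectively over the primary alcohol with MeI and K2CO3 in DMF at rt, the known O-alkylation of 1-hydroxy-4-pyridinones, to give 16.

3. Step 2. Ketalisation of the doubly α-oxygenated ketone may stall, or methanol may be lost toward C4 instead of C2, giving regioisomeric enol ethers. The fallback sets out from 4 and comes back at 6: the ester-stabilised enolate of 4 is formed with Cs2CO3 in DMF and O-methylated with the hard electrophile Me2SO4 (enolate O-alkylation in place of ketalisation–elimination), and the C-methylated by-product is removed by chromatography. No compound outside the compound list is made (F0).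

**Further compounds**

F1 | step 5 | 4-(benzyloxy)-2,3-dimethoxybut-2-en-1-ol | OCC(OC)=C(OC)COCc1ccccc1
F2 | step 5 | 4-(benzyloxy)-2,3-dimethoxybut-2-enal | O=CC(OC)=C(OC)COCc1ccccc1
F3 | step 5 | (3R)-2-[4-(benzyloxy)-1-hydroxy-2,3-dimethoxybut-2-en-1-yl]-3-octylcyclohexan-1-one | CCCCCCCC[C@@H]1CCCC(=O)C1C(O)C(OC)=C(OC)COCc1ccccc1
F4 | step 8 | (5R)-1-hydroxy-2-(hydroxymethyl)-3-methoxy-5-octyl-5,6,7,8-tetrahydroquinolin-4(1H)-one | CCCCCCCC[C@@H]1CCCc2c1c(=O)c(OC)c(CO)n2O
F0 | step 2 | none | none
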